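## The problem

Compound 23 is a linear procyanidin trimer: three flavan-3-ol units of the epicatechin type (2R,3R, 2,3-cis) are joined by two bonds from C4 of one unit to C6 of ring A of the next, both 4β (3,4-trans), giving eight stereocentres (top and middle unit 2R,3R,4S, lower unit 2R,3R). The first difficulty is regiochemical: a flavan-4-yl cation attacks a 5,7-dioxygenated ring A at C8 in preference to C6, so the 4→6 connectivity has to be built into the route. The second is stereochemical: inside a 4-substituted unit the three contiguous centres can control one another (C2 and C3 through an alkene geometry, C4 through its trans relation to O3), but the units are insulated from each other by flat aromatic rings, so the absolute sense must be set separately in each unit. The third is stability: the doubly benzylic C4–aryl bonds cleave under protic acid, the benzylic C2–O1 ether opens and epimerizes once phenols are free and base is present, and free catechols oxidize in air, so all phenols stay masked until a last, neutral step. The structure offers two handles. In ring C of the top and of the middle unit, O1–C8a–C4a–C4 are the atoms of an ortho-quinone methide whose methide carbon C4 carries the next aryl ring and is therefore stabilized and prochiral, while C2–C3 are those of a β-oxygenated styrene. In ring A of the middle unit the linking carbon C6 lies between O5 and O7 and para to O1, so an aryl ring attached through this carbon is symmetrical and closing the pyran ring on either side of the para oxygen can only give the 4→6 isomer; the lower unit has no C4 substituent and is (−)-epicatechin itself.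

## Retrosynthesis

**Unmasking (23 from 22 from 21).** The last cuts are thirteen O–benzyl bonds and one C8–Br bond, all removed by one buffered hydrogenolysis of 22. This is the only deprotection that leaves the interflavan bonds and the benzylic C2–O1 ethers intact. The two pivalates of 21 are taken off one step earlier by hydride, while every phenol is still protected, so no base meets a free phenol. The forward steps must not generate acid in the hydrogenolysis.

**Middle pyran ring (21 from 19 and 3, through methide 20).** O1–C2 and C3–C4 of the middle ring C are cut. The neighbouring cut, C4(middle)–C6(lower) by cation arylation of a finished middle unit, would have to fight the C8 preference, and it would make none of the three stereocentres. The precursor 19 lacks one ring and three stereocentres. The forward reaction must be cis-specific for the (Z)-alkene, trans-selective at C4, and controlled in its facial sense by the catalyst although two chiral neighbours are present.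

**Attachment of the lower unit (19 from 12 and 17, through 18).** The C4(middle)–C6(lower) bond is cut as the addition of a 6-metallated lower unit to the salicylaldehyde 12. Annulating the lower pyran ring as well was weighed and dropped: its methide would be an unsubstituted CH2 terminus, which offers the chiral acid no prochiral carbon, and the unit is available enantiopure as (−)-epicatechin 13. The price is a C6-selective nucleophile. It is met by benzylation (14, 15), bromination at the more reactive C8 (16), iodination at the only remaining activated position C6 (17) and selective iodine–lithium exchange (18). The bromine leaves in the final hydrogenolysis. The forward step needs exchange at iodine only and addition to a crowded aldehyde without attack on the pivalate.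

**C1 handle on the middle ring (12 from 11 from 10).** The formyl C–C bond and the O–Si bond are cut. Formylation is tied to the free phenol as its magnesium phenoxide, so ring A of the top unit, whose C6 and C8 are just as electron-rich but carry no free hydroxyl, cannot compete. The two positions ortho to the phenol are equivalent by rotation of the aryl ring, so one aldehyde results and the 4→6 linkage is fixed.

**Top pyran ring, the key cut (10 from 8 and 3, through methide 9).** O1–C2 and C3–C4 of ring C of the top unit are cut. Against the classical C4–aryl disconnection of a preformed flavan, this cut forms two bonds, the ring and all three stereocentres at once. It also brings in the middle ring through its symmetry axis. The precursor 8 is a diaryl carbinol used as the racemate. The forward reaction needs flavan (not isoflavan) regiochemistry, ortho- (not para-) methide formation, 2,3-cis, 3,4-trans and face selection.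

**Diaryl carbinol (8 from 5 and 6, through 7).** The C4–aryl bond is cut as an aryllithium addition. Both rings come from the same phenol 4: ortho-formylation gives the ring A salicylaldehyde 5, and silylation followed by lithiation between the two benzyloxy groups gives the para-differentiated middle ring 7. The bulky triisopropylsilyl ether marks the future O1 of the middle unit, survives the lithium reagent and keeps metalation away from its own ortho positions.

**Dienophile (3 from 2 from 1).** The enol C–O bond is cut as an anti-Markovnikov addition of pivalic acid to alkyne 2, which sets the (Z) geometry. The alkyne comes from aldehyde 1 by one-carbon homologation. The acyloxy group is chosen over an alkoxy group so that the aryl ring, not the oxygen, decides which alkene carbon is nucleophilic.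

## Roads not taken

**Alternative 1:** silicon-tethered pyran transposition. The cut is the O1–C2 bond of the lower unit. That unit would first be attached through C8, the position a flavan-4-yl cation prefers. In the key step its O1–C2 bond is ionized with participation of a 3-acetate, and the C5 oxygen closes onto C2 on the other side of C4a, giving the 6-linked, silylene-bridged trimer A1. A di-tert-butylsilylene from O3 of the middle unit captures the released phenol oxygen and so fixes the direction.
- Merits: all three units could come from (−)-epicatechin, so no C2 or C3 centre has to be made. The natural C8 preference is used and then corrected. Double inversion through the acyloxonium ion is meant to keep C2.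
- Weak points: the Lewis acid that ionizes C2–O1 also threatens both C4–aryl bonds. Participation by a cis-3-acetate needs the less populated half-chair, so C2 may scramble. The step corrects only the lower linkage, and the top–middle 4→6 bond still has to be solved separately. The substrate needs three different oxygen patterns (free O5, silylene, acetate), which costs steps. The ring-closing event itself has no close model.
- Comparison: this road is better in absolute stereocontrol at C2 and C3, which are bought, where the chosen plan relies on a chiral acid twice. The chosen plan never has to correct a linkage and never ionizes C2 of a finished unit.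

**Alternative 2:** triple aryl C–O coupling. The cuts are the three O1–C8a bonds. In the key step three secondary benzylic hydroxyl groups (the future O1 atoms on C2) displace three aryl bromides under copper or palladium catalysis and close all three pyran rings at once, giving the dodeca-O-benzyl tris(silyl ether) A2.
- Merits: C2 is never a cation, since its C–O bond exists beforehand and only the aryl C–O bond is made, so the C2 configuration is safe. The bromine atoms mark C8a, so regiochemistry is unambiguous. Three rings form in one operation.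
- Weak points: the whole stereochemical problem moves to an open-chain precursor with eight stereocentres, two of them diaryl-substituted C4 centres, which must be set without the help of a ring. Electron-rich, ortho-substituted aryl bromides add slowly to the metal. Secondary benzylic alkoxides on palladium tend to lose β-hydride, and copper variants need heat. Three couplings in one molecule multiply every loss.
- Comparison: this road is superior in separating ring closure from stereocentre formation and in protecting C2. The chosen plan answers with step economy: each annulation makes two bonds, a ring and three stereocentres from simple pieces, while the open chain would need a long linear build-up.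

**Alternative 3:** central ring A by cyclobutenone–siloxyalkyne benzannulation. The cuts are two C–C bonds of ring A of the middle unit. A four-carbon ketene precursor attached to C4 of the top unit and a two-carbon siloxy-substituted partner, which carries the open C2–C3–C4 chain of the middle unit and the lower ring, merge in a thermal electrocyclic cascade. The product is the pentasubstituted phenol A3, whose only free hydroxyl is the future O1 of the middle unit.
- Merits: the substitution pattern of the central ring follows from the mechanism, so the 4→6 question does not arise. The union is convergent. The phenol needed for ring closure is differentiated automatically. No chiral catalyst is needed in this step.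
- Weak points: both partners are elaborate and carry stereocentres next to the reacting π systems (a propargylic, benzylic centre that can isomerize, and C4 of the top unit next to a strained enone). The cascade needs heat. Afterwards the middle pyran ring still has to be closed by displacement of a benzylic acetate at C2, where 2,3-cis is not assured, and the lower pyran ring is still missing.
- Comparison: in fixing the interflavan regiochemistry this road is as good as the chosen plan. The chosen plan gets the same certainty from the symmetry of a simple ring and forms the pyran ring with its three stereocentres in the same step.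

Key step: step 6

Assumption: the enantiomer of the phosphoric acid that leads to the (2R,3R,4S) adduct 10 is meant in step 6, and the one that leads to 21 in step 14; a trial settles the choice.
Assumption: phenol 4 is bought; it is also accessible from phloroglucinol by partial benzylation.

## Route

Step 1
Reactants: 1 3,4-bis(benzyloxy)benzaldehyde
Product: 2 1,2-bis(benzyloxy)-4-ethynylbenzene
Conditions: dimethyl (1-diazo-2-oxopropyl)phosphonate, K2CO3, MeOH/THF, rt
Reagents that add atoms: dimethyl (1-diazo-2-oxopropyl)phosphonate, COP(=O)(OC)C(=[N+]=[N-])C(C)=O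
Why: Ohira–Bestmann homologation: methanolysis of the acetyl group frees the diazomethylphosphonate anion, which olefinates the aldehyde; loss of N2 and a 1,2-hydrogen shift give the terminal alkyne, and benzyl ethers are inert.

Step 2
Reactants: 2 1,2-bis(benzyloxy)-4-ethynylbenzene
Product: 3 (Z)-2-[3,4-bis(benzyloxy)phenyl]ethenyl pivalate
Conditions: pivalic acid, Ru(2-methylallyl)2(dppb) (2 mol %; dppb = 1,4-bis(diphenylphosphino)butane), toluene, 60 °C
Reagents that add atoms: pivalic acid, CC(C)(C)C(=O)O
Why: Ruthenium-catalysed anti-Markovnikov addition of a carboxylic acid to a terminal alkyne through a metal vinylidene; the carboxylate adds to the carbon bound to the metal and protonolysis leaves aryl and acyloxy groups cis, so the (Z)-enol ester should result.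

Step 3
Reactants: 4 3,5-bis(benzyloxy)phenol
Product: 5 4,6-bis(benzyloxy)-2-hydroxybenzaldehyde
Conditions: MgCl2, Et3N, (CH2O)n, MeCN, reflux
Reagents that add atoms: paraformaldehyde (as formaldehyde), C=O
Why: Magnesium-mediated ortho-formylation (Casiraghi–Skattebøl): the magnesium phenoxide delivers formaldehyde to the ortho carbon and a second formaldehyde oxidizes the benzylic alkoxide by hydride transfer; the two ortho positions are equivalent.

Step 4
Reactants: 4 3,5-bis(benzyloxy)phenol
Product: 6 [3,5-bis(benzyloxy)phenoxy]triisopropylsilane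
Conditions: i-Pr3SiCl, imidazole, DMF, rt
Reagents that add atoms: chlorotriisopropylsilane, CC(C)[Si](Cl)(C(C)C)C(C)C
Why: Standard silylation of a phenol; the triisopropylsilyl ether is chosen because it withstands n-BuLi and shields its own ortho positions.

Step 5
Reactants: 6 [3,5-bis(benzyloxy)phenoxy]triisopropylsilane, 5 4,6-bis(benzyloxy)-2-hydroxybenzaldehyde
Product: 8 [4,6-bis(benzyloxy)-2-hydroxyphenyl][2,6-bis(benzyloxy)-4-(triisopropylsilyloxy)phenyl]methanol (racemic), via aryllithium 7 (not isolated)
Conditions: 6 (2.2 equiv), n-BuLi (2.1 equiv), THF, 0 °C; then 5, −78 → 0 °C; aq. NH4Cl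
Reagents that add atoms: none
Why: Directed ortho-lithiation at the only C–H flanked by two benzyloxy groups, then addition to the salicylaldehyde, whose phenol consumes one equivalent of 7 (recovered as 6), the usual way to ortho-hydroxybenzhydrols. The carbinol centre is formed without control and is lost on ionization in step 6.

Step 6
Reactants: 8 [4,6-bis(benzyloxy)-2-hydroxyphenyl][2,6-bis(benzyloxy)-4-(triisopropylsilyloxy)phenyl]methanol, 3 (Z)-2-[3,4-bis(benzyloxy)phenyl]ethenyl pivalate
Product: 10 (2R,3R,4S)-5,7-bis(benzyloxy)-2-[3,4-bis(benzyloxy)phenyl]-4-[2,6-bis(benzyloxy)-4-(triisopropylsilyloxy)phenyl]chroman-3-yl pivalate, via ortho-quinone methide 9 (not isolated)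
Conditions: 3,3'-bis(2,4,6-triisopropylphenyl)-1,1'-binaphthyl-2,2'-diyl hydrogen phosphate [TRIP] (10 mol %; the enantiomer that delivers the (2R,3R,4S) adduct), 3 (2 equiv), 4 Å molecular sieves, toluene, 0 °C → rt
Reagents that add atoms: none
Why: The acid ionizes the doubly benzylic carbinol to the (E)-ortho-quinone methide 9, which stays bound to the chiral phosphate through its oxygen. The enol ester adds with its acyloxy-bearing carbon to the methide carbon (C3–C4) and the developing 3,4-dialkoxybenzyl cation at C2 is captured by the methide oxygen (O1–C2), an asynchronous inverse-demand oxa-[4+2] cycloaddition; the closest known reaction type is the chiral Brønsted acid-catalysed [4+2] of ortho-hydroxybenzhydrols with styrenes and other electron-rich alkenes. Ring C closes as the six-membered ring of this cycloaddition (in the stepwise limit, 6-endo capture of the C2 cation by the phenolic oxygen). C2 and C3 become cis because the (Z)-alkene adds suprafacially; C4 becomes trans to the pivalate through an exo approach, since the two ortho benzyloxy groups of the methide aryl and the 5-benzyloxy group leave no room for an endo ester; the absolute sense at C4, and with it at C2 and C3, is set by the catalyst, which shields one face of the bound methide. The flavan (not isoflavan) regiochemistry that the step needs is secured by the pivaloyloxy group being a much weaker donor than the 3,4-bis(benzyloxy)phenyl group. Only the ortho-quinone methide can form because the para oxygen of the second ring is silylated, and Friedel–Crafts attack by the free C6 and C8 positions of ring A is held back by the crowding of the diaryl methide and by the excess of 3.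

Step 7
Reactants: 10 (2R,3R,4S)-5,7-bis(benzyloxy)-2-[3,4-bis(benzyloxy)phenyl]-4-[2,6-bis(benzyloxy)-4-(triisopropylsilyloxy)phenyl]chroman-3-yl pivalate
Product: 11 (2R,3R,4S)-5,7-bis(benzyloxy)-2-[3,4-bis(benzyloxy)phenyl]-4-[2,6-bis(benzyloxy)-4-hydroxyphenyl]chroman-3-yl pivalate
Conditions: Bu4NF, AcOH, THF, 0 °C
Reagents that add atoms: none
Why: Fluoride cleavage of an aryl silyl ether; the acetic acid buffer keeps the medium from becoming basic, so the pivalate and the C2 centre are not touched.

Step 8
Reactants: 11 (2R,3R,4S)-5,7-bis(benzyloxy)-2-[3,4-bis(benzyloxy)phenyl]-4-[2,6-bis(benzyloxy)-4-hydroxyphenyl]chroman-3-yl pivalate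
Product: 12 (2R,3R,4R)-5,7-bis(benzyloxy)-2-[3,4-bis(benzyloxy)phenyl]-4-[2,6-bis(benzyloxy)-3-formyl-4-hydroxyphenyl]chroman-3-yl pivalate (same spatial arrangement as 11; only the ranking at C4 changes)
Conditions: MgCl2, Et3N, (CH2O)n, THF, reflux
Reagents that add atoms: paraformaldehyde (as formaldehyde), C=O
Why: The same magnesium-mediated ortho-formylation as in step 3, which is its close model; only the ring with the free phenol reacts, and its two ortho positions are equivalent by rotation, so one aldehyde forms and the 4→6 linkage is fixed.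

Step 9
Reactants: 13 (−)-epicatechin
Product: 14 (2R,3R)-5,7-bis(benzyloxy)-2-[3,4-bis(benzyloxy)phenyl]chroman-3-ol
Conditions: BnBr, K2CO3, DMF, 0 °C → rt
Reagents that add atoms: benzyl bromide, BrCc1ccccc1
Why: Williamson etherification of the four phenols; carbonate does not deprotonate the secondary alcohol and room temperature avoids epimerization at C2.

Step 10
Reactants: 14 (2R,3R)-5,7-bis(benzyloxy)-2-[3,4-bis(benzyloxy)phenyl]chroman-3-ol
Product: 15 (2R,3R)-3,5,7-tris(benzyloxy)-2-[3,4-bis(benzyloxy)phenyl]chroman
Conditions: NaH, BnBr, DMF, 0 °C → rt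
Reagents that add atoms: benzyl bromide, BrCc1ccccc1
Why: Williamson etherification of the secondary alkoxide; with no free phenol left, C2 cannot epimerize through a ring-opened quinone methide.

Step 11
Reactants: 15 (2R,3R)-3,5,7-tris(benzyloxy)-2-[3,4-bis(benzyloxy)phenyl]chroman
Product: 16 (2R,3R)-3,5,7-tris(benzyloxy)-2-[3,4-bis(benzyloxy)phenyl]-8-bromochroman
Conditions: NBS, CH2Cl2, −78 → 0 °C
Reagents that add atoms: N-bromosuccinimide, O=C1CCC(=O)N1Br
Why: Electrophilic aromatic bromination; in 5,7-dialkoxyflavans C8 is the most reactive carbon, far ahead of the catechol ring.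

Step 12
Reactants: 16 (2R,3R)-3,5,7-tris(benzyloxy)-2-[3,4-bis(benzyloxy)phenyl]-8-bromochroman
Product: 17 (2R,3R)-3,5,7-tris(benzyloxy)-2-[3,4-bis(benzyloxy)phenyl]-8-bromo-6-iodochroman
Conditions: NIS, CF3CO2H (cat.), CH2Cl2, 0 °C → rt; aq. Na2S2O3
Reagents that add atoms: N-iodosuccinimide, O=C1CCC(=O)N1I
Why: Electrophilic aromatic iodination at C6, the only remaining position of the trioxygenated ring, which is still more electron-rich than the dialkoxy ring B.

Step 13
Reactants: 17 (2R,3R)-3,5,7-tris(benzyloxy)-2-[3,4-bis(benzyloxy)phenyl]-8-bromo-6-iodochroman, 12 (2R,3R,4R)-5,7-bis(benzyloxy)-2-[3,4-bis(benzyloxy)phenyl]-4-[2,6-bis(benzyloxy)-3-formyl-4-hydroxyphenyl]chroman-3-yl pivalate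
Product: 19 (2R,3R,4R)-5,7-bis(benzyloxy)-2-[3,4-bis(benzyloxy)phenyl]-4-{2,6-bis(benzyloxy)-4-hydroxy-3-[hydroxy((2R,3R)-3,5,7-tris(benzyloxy)-2-[3,4-bis(benzyloxy)phenyl]-8-bromochroman-6-yl)methyl]phenyl}chroman-3-yl pivalate (both carbinol epimers), via aryllithium 18 (not isolated)
Conditions: 17 (2.2 equiv), n-BuLi (2.2 equiv), THF, −78 °C; then 12, −78 → −30 °C; aq. NH4Cl
Reagents that add atoms: none
Why: Iodine–lithium exchange is much faster than bromine–lithium exchange, so C8–Br is kept; the aryllithium adds to the aldehyde, one equivalent being spent on the phenol and returning as 16, and the hindered pivalate is not attacked at low temperature. The carbinol centre is formed without control and is lost in step 14.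

Step 14
Reactants: 19 diaryl carbinol of step 13, 3 (Z)-2-[3,4-bis(benzyloxy)phenyl]ethenyl pivalate
Product: 21 3-O-pivaloyl-5,7,3',4'-tetra-O-benzylepicatechin-(4β→6)-3-O-pivaloyl-5,7,3',4'-tetra-O-benzylepicatechin-(4β→6)-3,5,7,3',4'-penta-O-benzyl-8-bromoepicatechin, via ortho-quinone methide 20 (not isolated)
Conditions: TRIP (10 mol %; whichever enantiomer leads to the 2R,3R middle unit), 3 (2 equiv), 4 Å molecular sieves, toluene, 0 °C → rt
Reagents that add atoms: none
Why: The same acid-catalysed oxa-[4+2] cycloaddition as in step 6, now through methide 20: C3–C4 and O1–C2 of the middle pyran ring form, the (Z)-alkene gives 2,3-cis, the exo approach gives 3,4-trans and the catalyst selects the face of the methide carbon. The stereocentres of the top and lower units lie several bonds from the methide carbon, so catalyst control is expected to dominate.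

Step 15
Reactants: 21 protected trimer of step 14
Product: 22 5,7,3',4'-tetra-O-benzylepicatechin-(4β→6)-5,7,3',4'-tetra-O-benzylepicatechin-(4β→6)-3,5,7,3',4'-penta-O-benzyl-8-bromoepicatechin
Conditions: i-Bu2AlH, CH2Cl2, −78 → −20 °C; aq. potassium sodium tartrate
Reagents that add atoms: none
Why: Reductive cleavage of the two hindered pivalates by a small hydride donor; benzyl ethers and the aryl bromide are inert and no base is present that could disturb C2.

Step 16
Reactants: 22 diol of step 15
Product: 23 epicatechin-(4β→6)-epicatechin-(4β→6)-epicatechin (CNP0163146.2)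
Conditions: H2 (1 atm), Pd(OH)2/C, NaOAc (1.5 equiv), THF/MeOH/H2O, rt
Reagents that add atoms: none
Why: Hydrogenolysis of thirteen benzyl ethers with concurrent hydrodebromination at C8 of the lower unit; the acetate buffer takes up the HBr so that the acid-labile interflavan bonds survive, and the C2–O1 and C4–aryl bonds of flavans are not cleaved under these neutral conditions.

## Compound list

1 | 3,4-bis(benzyloxy)benzaldehyde | O=Cc1ccc(OCc9ccccc9)c(OCc9ccccc9)c1 | starting material
2 | 1,2-bis(benzyloxy)-4-ethynylbenzene | C#Cc1ccc(OCc9ccccc9)c(OCc9ccccc9)c1 | intermediate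
3 | (Z)-2-[3,4-bis(benzyloxy)phenyl]ethenyl pivalate | CC(C)(C)C(=O)O/C=C\c1ccc(OCc9ccccc9)c(OCc9ccccc9)c1 | intermediate
4 | 3,5-bis(benzyloxy)phenol | Oc1cc(OCc9ccccc9)cc(OCc9ccccc9)c1 | starting material
5 | 4,6-bis(benzyloxy)-2-hydroxybenzaldehyde | O=Cc1c(O)cc(OCc9ccccc9)cc1OCc9ccccc9 | intermediate
6 | [3,5-bis(benzyloxy)phenoxy]triisopropylsilane | CC(C)[Si](Oc1cc(OCc9ccccc9)cc(OCc9ccccc9)c1)(C(C)C)C(C)C | intermediate
7 | [2,6-bis(benzyloxy)-4-(triisopropylsilyloxy)phenyl]lithium | [Li]c1c(OCc9ccccc9)cc(O[Si](C(C)C)(C(C)C)C(C)C)cc1OCc9ccccc9 | intermediate (not isolated)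
8 | [4,6-bis(benzyloxy)-2-hydroxyphenyl][2,6-bis(benzyloxy)-4-(triisopropylsilyloxy)phenyl]methanol (racemic) | OC(c1c(O)cc(OCc9ccccc9)cc1OCc9ccccc9)c1c(OCc9ccccc9)cc(O[Si](C(C)C)(C(C)C)C(C)C)cc1OCc9ccccc9 | intermediate
9 | (6E)-3,5-bis(benzyloxy)-6-{[2,6-bis(benzyloxy)-4-(triisopropylsilyloxy)phenyl]methylidene}cyclohexa-2,4-dien-1-one | O=C1C=C(OCc9ccccc9)C=C(OCc9ccccc9)/C1=C\c1c(OCc9ccccc9)cc(O[Si](C(C)C)(C(C)C)C(C)C)cc1OCc9ccccc9 | intermediate (not isolated)
10 | (2R,3R,4S)-5,7-bis(benzyloxy)-2-[3,4-bis(benzyloxy)phenyl]-4-[2,6-bis(benzyloxy)-4-(triisopropylsilyloxy)phenyl]chroman-3-yl pivalate | c9ccccc9COc1cc(OCc9ccccc9)c2c(c1)O[C@H](c1ccc(OCc9ccccc9)c(OCc9ccccc9)c1)[C@H](OC(=O)C(C)(C)C)[C@H]2c1c(OCc9ccccc9)cc(O[Si](C(C)C)(C(C)C)C(C)C)cc1OCc9ccccc9 | intermediate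
11 | (2R,3R,4S)-5,7-bis(benzyloxy)-2-[3,4-bis(benzyloxy)phenyl]-4-[2,6-bis(benzyloxy)-4-hydroxyphenyl]chroman-3-yl pivalate | c9ccccc9COc1cc(OCc9ccccc9)c2c(c1)O[C@H](c1ccc(OCc9ccccc9)c(OCc9ccccc9)c1)[C@H](OC(=O)C(C)(C)C)[C@H]2c1c(OCc9ccccc9)cc(O)cc1OCc9ccccc9 | intermediate
12 | (2R,3R,4R)-5,7-bis(benzyloxy)-2-[3,4-bis(benzyloxy)phenyl]-4-[2,6-bis(benzyloxy)-3-formyl-4-hydroxyphenyl]chroman-3-yl pivalate | c9ccccc9COc1cc(OCc9ccccc9)c2c(c1)O[C@H](c1ccc(OCc9ccccc9)c(OCc9ccccc9)c1)[C@H](OC(=O)C(C)(C)C)[C@H]2c1c(OCc9ccccc9)cc(O)c(C=O)c1OCc9ccccc9 | intermediate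
13 | (−)-epicatechin, (2R,3R)-2-(3,4-dihydroxyphenyl)chroman-3,5,7-triol | Oc1cc(O)c2c(c1)O[C@H](c1ccc(O)c(O)c1)[C@H](O)C2 | starting material
14 | (2R,3R)-5,7-bis(benzyloxy)-2-[3,4-bis(benzyloxy)phenyl]chroman-3-ol | c9ccccc9COc1cc(OCc9ccccc9)c2c(c1)O[C@H](c1ccc(OCc9ccccc9)c(OCc9ccccc9)c1)[C@H](O)C2 | intermediate
15 | (2R,3R)-3,5,7-tris(benzyloxy)-2-[3,4-bis(benzyloxy)phenyl]chroman | c9ccccc9COc1cc(OCc9ccccc9)c2c(c1)O[C@H](c1ccc(OCc9ccccc9)c(OCc9ccccc9)c1)[C@H](OCc9ccccc9)C2 | intermediate
16 | (2R,3R)-3,5,7-tris(benzyloxy)-2-[3,4-bis(benzyloxy)phenyl]-8-bromochroman | c9ccccc9COc1cc(OCc9ccccc9)c2c(c1Br)O[C@H](c1ccc(OCc9ccccc9)c(OCc9ccccc9)c1)[C@H](OCc9ccccc9)C2 | intermediate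
17 | (2R,3R)-3,5,7-tris(benzyloxy)-2-[3,4-bis(benzyloxy)phenyl]-8-bromo-6-iodochroman | c9ccccc9COc1c(I)c(OCc9ccccc9)c2c(c1Br)O[C@H](c1ccc(OCc9ccccc9)c(OCc9ccccc9)c1)[C@H](OCc9ccccc9)C2 | intermediate
18 | [(2R,3R)-3,5,7-tris(benzyloxy)-2-[3,4-bis(benzyloxy)phenyl]-8-bromochroman-6-yl]lithium | c9ccccc9COc1c([Li])c(OCc9ccccc9)c2c(c1Br)O[C@H](c1ccc(OCc9ccccc9)c(OCc9ccccc9)c1)[C@H](OCc9ccccc9)C2 | intermediate (not isolated)
19 | diaryl carbinol: 12 with its formyl carbon turned into CH(OH) bonded to C6 of the lower unit 16 (both carbinol epimers; full name in step 13) | c9ccccc9COc1cc(OCc9ccccc9)c2c(c1)O[C@H](c1ccc(OCc9ccccc9)c(OCc9ccccc9)c1)[C@H](OC(=O)C(C)(C)C)[C@H]2c1c(OCc9ccccc9)cc(O)c(C(O)c4c(OCc9ccccc9)c(Br)c5c(c4OCc9ccccc9)C[C@@H](OCc9ccccc9)[C@@H](c6ccc(OCc9ccccc9)c(OCc9ccccc9)c6)O5)c1OCc9ccccc9 | intermediate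
20 | ortho-quinone methide of 19: middle ring as 3,5-bis(benzyloxy)cyclohexa-2,4-dien-1-one carrying the top unit (through its C4) at C4 and an (E)-methylidene at C6 that bears the lower unit (through its C6) | c9ccccc9COc1cc(OCc9ccccc9)c2c(c1)O[C@H](c1ccc(OCc9ccccc9)c(OCc9ccccc9)c1)[C@H](OC(=O)C(C)(C)C)[C@H]2C1=C(OCc9ccccc9)/C(=C\c4c(OCc9ccccc9)c(Br)c5c(c4OCc9ccccc9)C[C@@H](OCc9ccccc9)[C@@H](c6ccc(OCc9ccccc9)c(OCc9ccccc9)c6)O5)C(=O)C=C1OCc9ccccc9 | intermediate (not isolated)
21 | 3-O-pivaloyl-5,7,3',4'-tetra-O-benzylepicatechin-(4β→6)-3-O-pivaloyl-5,7,3',4'-tetra-O-benzylepicatechin-(4β→6)-3,5,7,3',4'-penta-O-benzyl-8-bromoepicatechin | c9ccccc9COc1cc(OCc9ccccc9)c2c(c1)O[C@H](c1ccc(OCc9ccccc9)c(OCc9ccccc9)c1)[C@H](OC(=O)C(C)(C)C)[C@H]2c1c(OCc9ccccc9)cc2c(c1OCc9ccccc9)[C@H](c1c(OCc9ccccc9)c(Br)c3c(c1OCc9ccccc9)C[C@@H](OCc9ccccc9)[C@@H](c1ccc(OCc9ccccc9)c(OCc9ccccc9)c1)O3)[C@@H](OC(=O)C(C)(C)C)[C@@H](c1ccc(OCc9ccccc9)c(OCc9ccccc9)c1)O2 | intermediate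
22 | 5,7,3',4'-tetra-O-benzylepicatechin-(4β→6)-5,7,3',4'-tetra-O-benzylepicatechin-(4β→6)-3,5,7,3',4'-penta-O-benzyl-8-bromoepicatechin | c9ccccc9COc1cc(OCc9ccccc9)c2c(c1)O[C@H](c1ccc(OCc9ccccc9)c(OCc9ccccc9)c1)[C@H](O)[C@H]2c1c(OCc9ccccc9)cc2c(c1OCc9ccccc9)[C@H](c1c(OCc9ccccc9)c(Br)c3c(c1OCc9ccccc9)C[C@@H](OCc9ccccc9)[C@@H](c1ccc(OCc9ccccc9)c(OCc9ccccc9)c1)O3)[C@@H](O)[C@@H](c1ccc(OCc9ccccc9)c(OCc9ccccc9)c1)O2 | intermediate
23 | epicatechin-(4β→6)-epicatechin-(4β→6)-epicatechin (CNP0163146.2) | Oc1cc(O)c2c(c1)O[C@H](c1ccc(O)c(O)c1)[C@H](O)[C@H]2c1c(O)cc2c(c1O)[C@H](c1c(O)cc3c(c1O)C[C@@H](O)[C@@H](c1ccc(O)c(O)c1)O3)[C@@H](O)[C@@H](c1ccc(O)c(O)c1)O2 | target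

## Step count and risks

Total: 16 steps. Longest linear sequence: 9 steps (steps 4, 5, 6, 7, 8, 13, 14, 15, 16, from phenol 4).

**Step 6 (key step).** Three processes may intrude.
- The methide is crowded and strongly stabilized by six oxygen donors, so addition of a 1,2-disubstituted alkene may be slow enough for reversible hydration or retro-Friedel–Crafts fragmentation of the carbinol to compete.
- If the benzylic cation at C2 lives long enough, bond rotation or participation of the pivalate carbonyl before ring closure would erode the cis relationship.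
- The alkene carries no hydrogen-bond donor, so face selection rests on the ion pair alone and may be modest.

Fallback: the top unit is taken from the chiral pool and the middle ring is attached by flavan-4-yl cation arylation. The fallback sets out from 14. Oxidation at C4 with DDQ in the presence of 2-ethoxyethanol should give 5,7,3',4'-tetra-O-benzyl-4β-(2-ethoxyethoxy)epicatechin F1, and pivaloyl chloride with pyridine its 3-O-pivalate F2. Activation with catalytic Me3SiOTf at −78 °C in the presence of excess silyl ether 6 should bring the arene in at C4 trans to the participating pivalate, at the carbon of 6 that is para to the bulky silyl ether. The route is rejoined at 10. C2 and C3 are then bought, at the price of a regiochemical question on 6.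

**Step 14.** This is the most crowded methide of the route and the catalyst has to override two chiral neighbours; a mismatched pairing would show as poor facial selectivity, and the crowding as slow addition.

Fallback: the methide substituent is shrunk to an alkoxy group and the lower unit is introduced afterwards. The fallback sets out from 12. With trimethyl orthoformate and TRIP of the required handedness, the salicylaldehyde should give the methoxy-substituted methide, which adds 3 to give the 4-methoxy middle unit F3 (top unit of 12 joined to a 2,3-cis-3-pivaloyloxy-4-methoxy pyran ring, C4 epimers). Catalytic Me3SiOTf then ionizes C4 and the C8-blocked nucleophile 16 attacks through C6, trans to the pivalate. The route is rejoined at 21, and steps 12 and 13 are no longer needed.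

**Step 13.** Aryllithium 18 is flanked by two benzyloxy groups and must add to a phenoxide-deactivated, crowded aldehyde; proton transfer, attack on the pivalate or incomplete selectivity for iodine over bromine may compete.

Fallback: the phenol is masked so that a neutral, more electrophilic aldehyde is attacked. The fallback sets out from 12. Allyl bromide and K2CO3 should give the allyl ether F4 (12 with O-allyl in place of the phenolic OH), to which one equivalent of 18 adds to give the O-allyl carbinol F5. Deallylation with Pd(PPh3)4 (zerovalent palladium) and morpholine under neutral conditions rejoins the route at 19.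

**Step 5.** n-BuLi may metalate a benzylic CH2 of the benzyl ethers (followed by [1,2]-Wittig rearrangement) instead of the ring carbon.

Fallback: the lithium reagent is made by halogen–metal exchange instead of deprotonation. The fallback sets out from 6. NBS should brominate the position para to the bulky silyl ether to give 2-bromo-1,3-bis(benzyloxy)-5-(triisopropylsilyloxy)benzene F6 (separated from any ortho isomer), and n-BuLi at −78 °C converts it into 7. The route is rejoined at aryllithium 7 and continues to 8.

## Further compounds

F1 | step 6 | 5,7,3',4'-tetra-O-benzyl-4β-(2-ethoxyethoxy)epicatechin | c9ccccc9COc1cc(OCc9ccccc9)c2c(c1)O[C@H](c1ccc(OCc9ccccc9)c(OCc9ccccc9)c1)[C@H](O)[C@H]2OCCOCC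
F2 | step 6 | 3-O-pivaloyl-5,7,3',4'-tetra-O-benzyl-4β-(2-ethoxyethoxy)epicatechin | c9ccccc9COc1cc(OCc9ccccc9)c2c(c1)O[C@H](c1ccc(OCc9ccccc9)c(OCc9ccccc9)c1)[C@H](OC(=O)C(C)(C)C)[C@H]2OCCOCC
F3 | step 14 | 3-O-pivaloyl-5,7,3',4'-tetra-O-benzylepicatechin-(4β→6)-3-O-pivaloyl-5,7,3',4'-tetra-O-benzyl-4-methoxyepicatechin (C4 epimers of the methoxy-bearing unit) | c9ccccc9COc1cc(OCc9ccccc9)c2c(c1)O[C@H](c1ccc(OCc9ccccc9)c(OCc9ccccc9)c1)[C@H](OC(=O)C(C)(C)C)[C@H]2c1c(OCc9ccccc9)cc2c(c1OCc9ccccc9)C(OC)[C@@H](OC(=O)C(C)(C)C)[C@@H](c1ccc(OCc9ccccc9)c(OCc9ccccc9)c1)O2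
F4 | step 13 | O-allyl ether of 12: (2R,3R,4R)-4-[4-(allyloxy)-2,6-bis(benzyloxy)-3-formylphenyl]-5,7-bis(benzyloxy)-2-[3,4-bis(benzyloxy)phenyl]chroman-3-yl pivalate | c9ccccc9COc1cc(OCc9ccccc9)c2c(c1)O[C@H](c1ccc(OCc9ccccc9)c(OCc9ccccc9)c1)[C@H](OC(=O)C(C)(C)C)[C@H]2c1c(OCc9ccccc9)cc(OCC=C)c(C=O)c1OCc9ccccc9
F5 | step 13 | O-allyl ether of carbinol 19 (both carbinol epimers) | c9ccccc9COc1cc(OCc9ccccc9)c2c(c1)O[C@H](c1ccc(OCc9ccccc9)c(OCc9ccccc9)c1)[C@H](OC(=O)C(C)(C)C)[C@H]2c1c(OCc9ccccc9)cc(OCC=C)c(C(O)c4c(OCc9ccccc9)c(Br)c5c(c4OCc9ccccc9)C[C@@H](OCc9ccccc9)[C@@H](c6ccc(OCc9ccccc9)c(OCc9ccccc9)c6)O5)c1OCc9ccccc9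
F6 | step 5 | 2-bromo-1,3-bis(benzyloxy)-5-(triisopropylsilyloxy)benzene | Brc1c(OCc9ccccc9)cc(O[Si](C(C)C)(C(C)C)C(C)C)cc1OCc9ccccc9
A1 | alternative 1 | dodeca-O-benzyl 4→6,4→6 trimer with a di-tert-butylsilylene bridging O3 of the middle unit and O5 of the lower unit, lower unit as 3-O-acetate | c9ccccc9COc1cc(OCc9ccccc9)c2c(c1)O[C@H](c1ccc(OCc9ccccc9)c(OCc9ccccc9)c1)[C@H](OCc9ccccc9)[C@H]2c1c(OCc9ccccc9)cc2c(c1OCc9ccccc9)[C@H](c1c(OCc9ccccc9)cc3c(c1O4)C[C@@H](OC(C)=O)[C@@H](c1ccc(OCc9ccccc9)c(OCc9ccccc9)c1)O3)[C@@H](O[Si]4(C(C)(C)C)C(C)(C)C)[C@@H](c1ccc(OCc9ccccc9)c(OCc9ccccc9)c1)O2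
A2 | alternative 2 | dodeca-O-benzyl tris(3-O-tert-butyldimethylsilyl) epicatechin-(4β→6)-epicatechin-(4β→6)-epicatechin | c9ccccc9COc1cc(OCc9ccccc9)c2c(c1)O[C@H](c1ccc(OCc9ccccc9)c(OCc9ccccc9)c1)[C@H](O[Si](C)(C)C(C)(C)C)[C@H]2c1c(OCc9ccccc9)cc2c(c1OCc9ccccc9)[C@H](c1c(OCc9ccccc9)cc3c(c1OCc9ccccc9)C[C@@H](O[Si](C)(C)C(C)(C)C)[C@@H](c1ccc(OCc9ccccc9)c(OCc9ccccc9)c1)O3)[C@@H](O[Si](C)(C)C(C)(C)C)[C@@H](c1ccc(OCc9ccccc9)c(OCc9ccccc9)c1)O2
A3 | alternative 3 | penta-O-benzyl top unit whose C4 carries the new middle ring A (2,6-bis(triisopropylsilyloxy)-4-hydroxyphenyl) bearing at its C3 the open middle-unit chain with 1-aryl (2,6-bis(benzyloxy)-4-(tert-butyldimethylsilyloxy)phenyl), 2-benzyloxy and 3-acetoxy-3-[3,4-bis(benzyloxy)phenyl] groups | c9ccccc9COc1cc(OCc9ccccc9)c2c(c1)O[C@H](c1ccc(OCc9ccccc9)c(OCc9ccccc9)c1)[C@H](OCc9ccccc9)[C@H]2c1c(O[Si](C(C)C)(C(C)C)C(C)C)cc(O)c(c1O[Si](C(C)C)(C(C)C)C(C)C)[C@H](c1c(OCc9ccccc9)cc(O[Si](C)(C)C(C)(C)C)cc1OCc9ccccc9)[C@@H](OCc9ccccc9)[C@@H](OC(C)=O)c1ccc(OCc9ccccc9)c(OCc9ccccc9)c1
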